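**Plan**

- Retrosynthesis: the benzyl ethers and a C3 carboxylate are removed first; the flavanone O1–C2 bond is then cut (oxa-Michael), followed by the alkylidene C=C bond (Knoevenagel). The aldehyde half is cut at the diaryl ether C–O bond (Ullmann) and at the flavone pyranone ring (chalcone oxidative cyclisation). The ketoester half is cut at the C3–CO2tBu bond (enolate C-acylation).
- Forward: the flavone ring is built first, the diaryl ether is joined next, the Knoevenagel condensation unites the two halves, and the flavanone pyranone ring closes last.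
- Enabling feature: flavanone C2 carries ring oxygen O1 and lies beta to the C4 ketone, and the A ring has a phenolic oxygen ortho to the acyl carbon. With a tert-butoxycarbonyl group on C3 the O1–C2 bond can be formed by a catalysed 6-endo oxa-Michael addition.
- Stereochemistry: the only stereocentre (2S) is set by a cinchona-thiourea catalyst in that closure. The C3 ester centre is transient and is erased by acidic decarboxylation, which does not open the ring.

Key step: step 8

Remark 1: benzyl ethers are used throughout because they should survive I2/DMSO flavone formation and the acidic decarboxylation. The second A-ring ortho hydroxyl is benzylated so that only one, carbonyl-chelated phenol can cyclise and the uncatalysed closure is suppressed.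

Remark 2: the quinidine-derived pseudoenantiomer of the thiourea catalyst is taken to deliver 2S. The quinine-derived one gives the opposite sense and would be used if the assignment proved reversed.

**Route**

Step 1
Reactants: 1 2',4',6'-trihydroxyacetophenone
Product: 2 1-[2,4-bis(benzyloxy)-6-hydroxyphenyl]ethanone
Conditions: BnBr (2.1 equiv), K2CO3 (2.2 equiv), DMF, rt to 60 °C
Reagents that add atoms: benzyl bromide, BrCc1ccccc1
Why: Williamson etherification in which the hydroxyl that stays hydrogen-bonded to the acetyl carbonyl is the least nucleophilic, so two equivalents should alkylate the 4-OH and one of the two equivalent ortho hydroxyls.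

Step 2
Reactants: 2 1-[2,4-bis(benzyloxy)-6-hydroxyphenyl]ethanone; 3 4-bromobenzaldehyde
Product: 4 (E)-1-[2,4-bis(benzyloxy)-6-hydroxyphenyl]-3-(4-bromophenyl)prop-2-en-1-one
Conditions: KOH (50% aq), EtOH–THF, rt
Reagents that add atoms: none
Why: Claisen–Schmidt condensation, the acetophenone enolate adding to the non-enolisable aldehyde and E1cB dehydration giving the E-chalcone.

Step 3
Reactants: 4 (E)-2'-hydroxy-4',6'-bis(benzyloxy)-4-bromochalcone
Product: 5 5,7-bis(benzyloxy)-2-(4-bromophenyl)-4H-chromen-4-one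
Conditions: I2 (10 mol%), DMSO, 130 °C
Reagents that add atoms: none
Why: I2/DMSO oxidative cyclisation of a 2'-hydroxychalcone (oxa-Michael closure, alpha-iodination and loss of HI, with DMSO reoxidising iodide), which benzyl ethers and the aryl bromide should tolerate.

Step 4
Reactants: 5 5,7-bis(benzyloxy)-2-(4-bromophenyl)-4H-chromen-4-one; 6 4-(benzyloxy)-3-hydroxybenzaldehyde
Product: 7 4-(benzyloxy)-3-{4-[5,7-bis(benzyloxy)-4-oxo-4H-chromen-2-yl]phenoxy}benzaldehyde
Conditions: CuI (10 mol%), picolinic acid (20 mol%), K3PO4 (2 equiv), DMSO, 90 °C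
Reagents that add atoms: none
Why: Ullmann-type copper-catalysed diaryl ether coupling, favoured because the bromide sits para to the electron-withdrawing chromone C2, picolinic acid ligation suits ortho-substituted phenoxides, and the non-enolisable aldehyde is inert to phosphate base.

Step 5
Reactants: 8 2',6'-dihydroxy-4'-methoxyacetophenone
Product: 9 1-[2-(benzyloxy)-6-hydroxy-4-methoxyphenyl]ethanone
Conditions: BnBr (1.05 equiv), K2CO3 (1.1 equiv), acetone, reflux
Reagents that add atoms: benzyl bromide, BrCc1ccccc1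
Why: Williamson mono-etherification of two equivalent hydroxyls, the remaining one being locked in a hydrogen bond to the carbonyl after the first alkylation and therefore much slower to react.

Step 6
Reactants: 9 1-[2-(benzyloxy)-6-hydroxy-4-methoxyphenyl]ethanone
Product: 10 tert-butyl 3-[2-(benzyloxy)-6-hydroxy-4-methoxyphenyl]-3-oxopropanoate
Conditions: LiHMDS (3.3 equiv), THF, −78 °C; Boc2O (1.1 equiv), −78 to 0 °C; aq NH4Cl
Reagents that add atoms: di-tert-butyl dicarbonate, CC(C)(C)OC(=O)OC(=O)OC(C)(C)C
Why: Claisen-type C-acylation of the phenoxide/enolate dianion, whose enolate carbon is the most nucleophilic site because the phenoxide is chelated, while the third equivalent of base stores the product as its enolate and the bulky tert-butyl ester resists lactonisation to a 4-hydroxycoumarin.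

Step 7
Reactants: 10 tert-butyl 3-[2-(benzyloxy)-6-hydroxy-4-methoxyphenyl]-3-oxopropanoate; 7 4-(benzyloxy)-3-{4-[5,7-bis(benzyloxy)-4-oxo-4H-chromen-2-yl]phenoxy}benzaldehyde
Product: 11 tert-butyl 2-[2-(benzyloxy)-6-hydroxy-4-methoxybenzoyl]-3-{4-(benzyloxy)-3-[4-(5,7-bis(benzyloxy)-4-oxo-4H-chromen-2-yl)phenoxy]phenyl}prop-2-enoate (E/Z mixture)
Conditions: piperidine (20 mol%), AcOH (20 mol%), 4 Å MS, toluene, rt
Reagents that add atoms: none
Why: Knoevenagel condensation via the iminium ion of the non-enolisable aldehyde, the buffered room-temperature medium being too weakly basic to close the carbonyl-chelated phenol prematurely.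

Step 8
Reactants: 11 alkylidene beta-ketoester (E/Z mixture)
Product: 12 tert-butyl (2S,3R)-5-(benzyloxy)-2-{4-(benzyloxy)-3-[4-(5,7-bis(benzyloxy)-4-oxo-4H-chromen-2-yl)phenoxy]phenyl}-7-methoxy-4-oxochromane-3-carboxylate (2,3-trans)
Conditions: quinidine-derived 9-amino-9-deoxy-epi-cinchona 3,5-bis(trifluoromethyl)phenyl thiourea (10 mol%), toluene–CH2Cl2, −25 °C
Reagents that add atoms: none
Why: The quinuclidine nitrogen activates the chelated phenol while the thiourea N–H pair binds the 1,3-dicarbonyl unit, and the phenoxide adds to the beta-carbon to give a catalyst-bound enolate that is protonated at C3. The closest known reaction is the cinchona-thiourea-catalysed intramolecular oxa-Michael addition of alkylidene beta-ketoesters to 3-carboxyflavanones. The pyranone ring closes in the 6-endo-trig mode, forming O1–C2. C2 is controlled by the catalyst, whose two-point hydrogen bonding to the beta-ketoester exposes one face of the beta-carbon to the tethered phenoxide, and C3 should settle trans to the aryl group by enolisation before it is removed in step 9. The step needs face selectivity over a racemic background closure, which the substrate secures by offering a single free phenol held in a hydrogen bond to the ketone, the other ortho oxygen being benzylated; the E and Z isomers are expected to equilibrate under the amine by reversible addition, so the mixture can be used.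

Step 9
Reactants: 12 tert-butyl (2S,3R)-3-carboxylate flavanone
Product: 14 (2S)-5-(benzyloxy)-2-{4-(benzyloxy)-3-[4-(5,7-bis(benzyloxy)-4-oxo-4H-chromen-2-yl)phenoxy]phenyl}-7-methoxychroman-4-one, via beta-keto acid 13 (not isolated)
Conditions: TsOH·H2O (0.5 equiv), toluene, 80 °C
Reagents that add atoms: none
Why: Acid-mediated tert-butyl ester cleavage with loss of isobutene followed by thermal decarboxylation of the beta-keto acid, under conditions that do not trigger the base-induced retro-oxa-Michael opening, so C2 is retained while the C3 centre disappears.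

Step 10
Reactants: 14 (2S)-tetra-O-benzyl biflavonoid
Product: 15 (2S)-2-{3-[4-(5,7-dihydroxy-4-oxo-4H-chromen-2-yl)phenoxy]-4-hydroxyphenyl}-5-hydroxy-7-methoxychroman-4-one
Conditions: H2 (1 atm), 10% Pd/C, EtOAc–THF, rt, stopped when the benzyl ethers are consumed
Reagents that add atoms: none
Why: Catalytic hydrogenolysis of the four aryl benzyl ethers under neutral conditions, which should be faster than reduction of the flavone C2=C3 bond or cleavage of the flavanone C2–O1 bond and cannot open the pyranone ring, so the 2S centre is carried through.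

**Compound list**

1 | 2',4',6'-trihydroxyacetophenone | CC(=O)c1c(O)cc(O)cc1O | starting material
2 | 1-[2,4-bis(benzyloxy)-6-hydroxyphenyl]ethanone | CC(=O)c1c(O)cc(OCc2ccccc2)cc1OCc1ccccc1 | intermediate
3 | 4-bromobenzaldehyde | O=Cc1ccc(Br)cc1 | starting material
4 | (E)-1-[2,4-bis(benzyloxy)-6-hydroxyphenyl]-3-(4-bromophenyl)prop-2-en-1-one | O=C(/C=C/c1ccc(Br)cc1)c1c(O)cc(OCc2ccccc2)cc1OCc1ccccc1 | intermediate
5 | 5,7-bis(benzyloxy)-2-(4-bromophenyl)-4H-chromen-4-one | O=c1cc(-c2ccc(Br)cc2)oc2cc(OCc3ccccc3)cc(OCc3ccccc3)c12 | intermediate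
6 | 4-(benzyloxy)-3-hydroxybenzaldehyde | O=Cc1ccc(OCc2ccccc2)c(O)c1 | starting material
7 | 4-(benzyloxy)-3-{4-[5,7-bis(benzyloxy)-4-oxo-4H-chromen-2-yl]phenoxy}benzaldehyde | O=Cc1ccc(OCc2ccccc2)c(Oc2ccc(-c3cc(=O)c4c(OCc5ccccc5)cc(OCc5ccccc5)cc4o3)cc2)c1 | intermediate
8 | 2',6'-dihydroxy-4'-methoxyacetophenone | CC(=O)c1c(O)cc(OC)cc1O | starting material
9 | 1-[2-(benzyloxy)-6-hydroxy-4-methoxyphenyl]ethanone | CC(=O)c1c(O)cc(OC)cc1OCc1ccccc1 | intermediate
10 | tert-butyl 3-[2-(benzyloxy)-6-hydroxy-4-methoxyphenyl]-3-oxopropanoate | COc1cc(O)c(C(=O)CC(=O)OC(C)(C)C)c(OCc2ccccc2)c1 | intermediate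
11 | tert-butyl 2-[2-(benzyloxy)-6-hydroxy-4-methoxybenzoyl]-3-{4-(benzyloxy)-3-[4-(5,7-bis(benzyloxy)-4-oxo-4H-chromen-2-yl)phenoxy]phenyl}prop-2-enoate (E/Z mixture) | COc1cc(O)c(C(=O)C(C(=O)OC(C)(C)C)=Cc2ccc(OCc3ccccc3)c(Oc3ccc(-c4cc(=O)c5c(OCc6ccccc6)cc(OCc6ccccc6)cc5o4)cc3)c2)c(OCc2ccccc2)c1 | intermediate
12 | tert-butyl (2S,3R)-5-(benzyloxy)-2-{4-(benzyloxy)-3-[4-(5,7-bis(benzyloxy)-4-oxo-4H-chromen-2-yl)phenoxy]phenyl}-7-methoxy-4-oxochromane-3-carboxylate | COc1cc(OCc2ccccc2)c2c(c1)O[C@H](c1ccc(OCc3ccccc3)c(Oc3ccc(-c4cc(=O)c5c(OCc6ccccc6)cc(OCc6ccccc6)cc5o4)cc3)c1)[C@@H](C(=O)OC(C)(C)C)C2=O | intermediate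
13 | (2S,3R)-5-(benzyloxy)-2-{4-(benzyloxy)-3-[4-(5,7-bis(benzyloxy)-4-oxo-4H-chromen-2-yl)phenoxy]phenyl}-7-methoxy-4-oxochromane-3-carboxylic acid | COc1cc(OCc2ccccc2)c2c(c1)O[C@H](c1ccc(OCc3ccccc3)c(Oc3ccc(-c4cc(=O)c5c(OCc6ccccc6)cc(OCc6ccccc6)cc5o4)cc3)c1)[C@@H](C(=O)O)C2=O | intermediate
14 | (2S)-5-(benzyloxy)-2-{4-(benzyloxy)-3-[4-(5,7-bis(benzyloxy)-4-oxo-4H-chromen-2-yl)phenoxy]phenyl}-7-methoxychroman-4-one | COc1cc(OCc2ccccc2)c2c(c1)O[C@H](c1ccc(OCc3ccccc3)c(Oc3ccc(-c4cc(=O)c5c(OCc6ccccc6)cc(OCc6ccccc6)cc5o4)cc3)c1)CC2=O | intermediate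
15 | (2S)-2-{3-[4-(5,7-dihydroxy-4-oxo-4H-chromen-2-yl)phenoxy]-4-hydroxyphenyl}-5-hydroxy-7-methoxychroman-4-one | COc1cc(O)c2c(c1)O[C@H](c1ccc(O)c(Oc3ccc(-c4cc(=O)c5c(O)cc(O)cc5o4)cc3)c1)CC2=O | target

**Summary**

Total step count: 10.
Longest linear sequence: 8 steps (steps 1, 2, 3, 4, 7, 8, 9, 10); the ketoester branch (steps 5 and 6) joins at step 7.

**Steps most likely to fail**

Step 8. Face selectivity may be insufficient, either through a competing uncatalysed closure or because the bulky 6'-benzyloxy group and the remote flavone carbonyl disturb the two-point binding of the catalyst. The fallback sets out from 7 and 9. These would be joined by Claisen–Schmidt condensation (KOH, EtOH–THF, rt) to give the (E)-2'-hydroxychalcone F1. This would be cyclised with NaOAc in refluxing EtOH to the racemic tetra-O-benzyl flavanone F2. The enantiomers would be separated by preparative SFC on a polysaccharide chiral stationary phase, and the 2R material re-equilibrated under the NaOAc conditions and recycled. The route is rejoined at 14.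

Step 6. Acylation may occur at oxygen (phenoxide or enolate) instead of carbon, or the product may lactonise with loss of tert-butoxide. The fallback sets out from 9. The chelated phenol would be masked (MOMCl, NaH, DMF, 0 °C) as the methoxymethyl ether F3. The plain ketone enolate would then be C-acylated (LiHMDS 2.2 equiv, Boc2O, THF, −78 °C) to give the protected beta-ketoester F4. The MOM group ortho to the carbonyl would be removed with catalytic HCl in MeOH at rt, which the tert-butyl ester and benzyl ether should survive. The route is rejoined at 10.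

Step 4. Coupling of the ortho-substituted phenoxide may be slow, leaving time for hydrodebromination of the flavone and base-induced degradation of the aldehyde. The fallback sets out from 6 and moves ether formation ahead of flavone construction. The aldehyde would be masked (ethylene glycol, cat. TsOH, toluene, Dean–Stark) as the dioxolane phenol F5. SNAr on 4-fluorobenzaldehyde (K2CO3, DMF, 120 °C) would give the diaryl ether aldehyde F6. Claisen–Schmidt condensation with 2 (KOH, EtOH–THF) would give the chalcone F7, and I2/DMSO cyclisation the flavone acetal F8. Acetal hydrolysis (aq HCl, THF, rt) would then return the route to 7.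

**Further compounds**

F1 | step 8 | (E)-1-[2-(benzyloxy)-6-hydroxy-4-methoxyphenyl]-3-{4-(benzyloxy)-3-[4-(5,7-bis(benzyloxy)-4-oxo-4H-chromen-2-yl)phenoxy]phenyl}prop-2-en-1-one | COc1cc(O)c(C(=O)/C=C/c2ccc(OCc3ccccc3)c(Oc3ccc(-c4cc(=O)c5c(OCc6ccccc6)cc(OCc6ccccc6)cc5o4)cc3)c2)c(OCc2ccccc2)c1
F2 | step 8 | racemic 5-(benzyloxy)-2-{4-(benzyloxy)-3-[4-(5,7-bis(benzyloxy)-4-oxo-4H-chromen-2-yl)phenoxy]phenyl}-7-methoxychroman-4-one | COc1cc(OCc2ccccc2)c2c(c1)OC(c1ccc(OCc3ccccc3)c(Oc3ccc(-c4cc(=O)c5c(OCc6ccccc6)cc(OCc6ccccc6)cc5o4)cc3)c1)CC2=O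
F3 | step 6 | 1-[2-(benzyloxy)-4-methoxy-6-(methoxymethoxy)phenyl]ethanone | CC(=O)c1c(OCOC)cc(OC)cc1OCc1ccccc1
F4 | step 6 | tert-butyl 3-[2-(benzyloxy)-4-methoxy-6-(methoxymethoxy)phenyl]-3-oxopropanoate | COCOc1cc(OC)cc(OCc2ccccc2)c1C(=O)CC(=O)OC(C)(C)C
F5 | step 4 | 2-(benzyloxy)-5-(1,3-dioxolan-2-yl)phenol | Oc1cc(C2OCCO2)ccc1OCc1ccccc1
F6 | step 4 | 4-[2-(benzyloxy)-5-(1,3-dioxolan-2-yl)phenoxy]benzaldehyde | O=Cc1ccc(Oc2cc(C3OCCO3)ccc2OCc2ccccc2)cc1
F7 | step 4 | (E)-1-[2,4-bis(benzyloxy)-6-hydroxyphenyl]-3-{4-[2-(benzyloxy)-5-(1,3-dioxolan-2-yl)phenoxy]phenyl}prop-2-en-1-one | O=C(/C=C/c1ccc(Oc2cc(C3OCCO3)ccc2OCc2ccccc2)cc1)c1c(O)cc(OCc2ccccc2)cc1OCc1ccccc1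
F8 | step 4 | 5,7-bis(benzyloxy)-2-{4-[2-(benzyloxy)-5-(1,3-dioxolan-2-yl)phenoxy]phenyl}-4H-chromen-4-one | O=c1cc(-c2ccc(Oc3cc(C4OCCO4)ccc3OCc3ccccc3)cc2)oc2cc(OCc3ccccc3)cc(OCc3ccccc3)c12
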